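## Retrosynthetic overview
1. The hydroquinone is unmasked last from its dimethyl ether (oxidative demethylation to the quinone, then dithionite reduction).
2. The C-8′–C-9′ bond is made by an intermolecular aldol addition of the lithium enolate of an (S)-α-silyloxy methyl ketone (C-9′ to C-16′) to an aryl dienal (arene plus C-1′ to C-8′). Dehydration gives a dienone, and reductive 1,3-transposition of its tosylhydrazone removes the C-10′ carbonyl and places the 9′E alkene.
3. The ketone half comes from geraniol: Sharpless epoxidation sets the S carbinol carbon, then epoxy chloride, alkyne, hydration, silylation.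
4. The aldehyde half comes from an arylcopper plus geranyl bromide, then E-selective SeO2 oxidation of the terminal methyl group and MnO2 oxidation.
5. No ring is formed; the benzene ring is carried from 4-methoxy-2-methylphenol.

Assumption: side-chain atoms are numbered C-1′ (benzylic CH2) to C-16′ as in the target, and 4-methoxy-2-methylphenol, geranyl bromide and geraniol are bought.

## Route

Step 1
Reactants: 1 4-methoxy-2-methylphenol
Product: 2 2-bromo-4-methoxy-6-methylphenol
Conditions: NBS, CH2Cl2, 0 °C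
Reagents that add atoms: N-bromosuccinimide, O=C1CCC(=O)N1Br
Why: Electrophilic aromatic bromination is directed by the free hydroxyl to its only open ortho position (the para position carries OMe), which gives the substitution pattern needed for the later chain attachment.

Step 2
Reactants: 2 2-bromo-4-methoxy-6-methylphenol
Product: 3 1-bromo-2,5-dimethoxy-3-methylbenzene
Conditions: MeI, K2CO3, DMF, 25 °C
Reagents that add atoms: iodomethane, CI
Why: Williamson ether synthesis (SN2 of the phenoxide on MeI) masks the phenol as a methyl ether that survives the organolithium, enolate and borane steps.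

Step 3
Reactants: 3 1-bromo-2,5-dimethoxy-3-methylbenzene; 4 geranyl bromide, (2E)-1-bromo-3,7-dimethylocta-2,6-diene
Product: 7 1-[(2E)-3,7-dimethylocta-2,6-dien-1-yl]-2,5-dimethoxy-3-methylbenzene, via aryllithium 5 (not isolated), via arylcopper 6 (not isolated)
Conditions: n-BuLi, THF, −78 °C; CuBr·SMe2, −78 to −30 °C; then 4, −30 to 0 °C
Reagents that add atoms: none
Why: Bromine–lithium exchange and transmetallation to the arylcopper allow an SN2-type allylic substitution on the primary allylic bromide, which keeps the 2′E double bond and gives little SN2′ product.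

Step 4
Reactants: 7 1-[(2E)-3,7-dimethylocta-2,6-dien-1-yl]-2,5-dimethoxy-3-methylbenzene
Product: 8 (2E,6E)-8-(2,5-dimethoxy-3-methylphenyl)-2,6-dimethylocta-2,6-dien-1-ol
Conditions: SeO2 (0.3 equiv), t-BuOOH, salicylic acid (0.1 equiv), CH2Cl2, 0 to 25 °C
Reagents that add atoms: tert-butyl hydroperoxide, CC(C)(C)OO (oxygen relayed by catalytic SeO2, O=[Se]=O)
Why: Selenium dioxide allylic oxidation (ene reaction then [2,3]-sigmatropic shift) hydroxylates the E-methyl group of the terminal trisubstituted alkene, so the 6′ alkene is obtained with E geometry.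

Step 5
Reactants: 8 (2E,6E)-8-(2,5-dimethoxy-3-methylphenyl)-2,6-dimethylocta-2,6-dien-1-ol
Product: 9 (2E,6E)-8-(2,5-dimethoxy-3-methylphenyl)-2,6-dimethylocta-2,6-dienal
Conditions: MnO2, CH2Cl2, 25 °C
Reagents that add atoms: none
Why: MnO2 oxidises the allylic alcohol chemoselectively to the α-branched enal without changing the E geometry or touching the electron-rich arene.

Step 6
Reactants: 10 geraniol, (2E)-3,7-dimethylocta-2,6-dien-1-ol
Product: 11 (2S,3S)-2,3-epoxygeraniol, [(2S,3S)-3-methyl-3-(4-methylpent-3-en-1-yl)oxiran-2-yl]methanol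
Conditions: Ti(OiPr)4 (5 mol%), L-(+)-diethyl tartrate (6 mol%), t-BuOOH, 4 Å molecular sieves, CH2Cl2, −20 °C
Reagents that add atoms: tert-butyl hydroperoxide, CC(C)(C)OO
Why: Katsuki–Sharpless asymmetric epoxidation with the titanium–L-(+)-tartrate catalyst epoxidises only the allylic-alcohol alkene on one face (about 95% ee), and the (3S) carbon so formed becomes the S carbinol carbon C-11′ of the target.

Step 7
Reactants: 11 (2S,3S)-2,3-epoxygeraniol
Product: 12 (2R,3S)-1-chloro-2,3-epoxy-3,7-dimethyloct-6-ene (same spatial arrangement as 11; the C-2 descriptor changes only through CIP priority)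
Conditions: PPh3, CCl4, NaHCO3, reflux
Reagents that add atoms: tetrachloromethane, ClC(Cl)(Cl)Cl
Why: Appel chlorination replaces the primary hydroxyl by chloride (SN2 at CH2) under buffered conditions that leave the epoxide and both stereocentres untouched.

Step 8
Reactants: 12 (2R,3S)-1-chloro-2,3-epoxy-3,7-dimethyloct-6-ene
Product: 14 (3S)-3,7-dimethyloct-6-en-1-yn-3-ol ((S)-dehydrolinalool), via lithium chloroalkenyl alkoxide 13 (not isolated)
Conditions: LiN(iPr)2 (3.3 equiv), THF, −40 to −20 °C; then H2O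
Reagents that add atoms: none
Why: Base-induced double elimination (deprotonation next to chlorine opens the epoxide to the chloroalkenyl alkoxide, then dehydrochlorination gives the alkyne) never breaks the C-3–O bond, so the tertiary carbinol keeps the S configuration.

Step 9
Reactants: 14 (3S)-3,7-dimethyloct-6-en-1-yn-3-ol
Product: 16 (3S)-3-hydroxy-3,7-dimethyloct-6-en-2-one, via cyclic carbonate 15 (not isolated)
Conditions: AgOAc (5 mol%), DBU, CO2 (1 atm), MeCN, 25 °C; then H2O, 60 °C
Reagents that add atoms: carbon dioxide, O=C=O; water, O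
Why: Silver-catalysed carboxylative cyclisation of the propargylic alcohol and hydrolysis of the resulting enol carbonate amount to a Markovnikov alkyne hydration under basic conditions that spare the trisubstituted alkene and the stereocentre.

Step 10
Reactants: 16 (3S)-3-hydroxy-3,7-dimethyloct-6-en-2-one
Product: 17 (3S)-3,7-dimethyl-3-(triethylsilyloxy)oct-6-en-2-one
Conditions: Et3SiOTf, 2,6-lutidine, CH2Cl2, −78 to 0 °C
Reagents that add atoms: triethylsilyl trifluoromethanesulfonate, CC[Si](CC)(CC)OS(=O)(=O)C(F)(F)F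
Why: Silylation with the silyl triflate protects the hindered tertiary alcohol, so that the methyl group is the only acidic site of the ketone in the next step.

Step 11
Reactants: 17 (3S)-3,7-dimethyl-3-(triethylsilyloxy)oct-6-en-2-one; 9 (2E,6E)-8-(2,5-dimethoxy-3-methylphenyl)-2,6-dimethylocta-2,6-dienal
Product: 19 (6S,10E,14E)-16-(2,5-dimethoxy-3-methylphenyl)-9-hydroxy-2,6,10,14-tetramethyl-6-(triethylsilyloxy)hexadeca-2,10,14-trien-7-one (both C-9 epimers), via lithium enolate 18 (not isolated)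
Conditions: LiN(iPr)2, THF, −78 °C; then 9, −78 °C; AcOH quench
Reagents that add atoms: none
Why: Directed crossed aldol addition, in which the kinetic lithium enolate of a ketone with a single enolisable position adds 1,2 to the α-branched enal and joins the two halves at C-8′–C-9′; the new carbinol centre forms unselectively and is removed in step 12.

Step 12
Reactants: 19 the aldol adduct
Product: 21 (6S,8E,10E,14E)-16-(2,5-dimethoxy-3-methylphenyl)-2,6,10,14-tetramethyl-6-(triethylsilyloxy)hexadeca-2,8,10,14-tetraen-7-one, via acetate 20 (not isolated)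
Conditions: Ac2O, Et3N, DMAP (cat.), CH2Cl2, 0 °C; then DBU, 25 °C
Reagents that add atoms: none
Why: Acetylation and E1cB elimination complete the aldol condensation and give the thermodynamically favoured E enone of the conjugated dienone.

Step 13
Reactants: 21 the dienone
Product: 22 the N′-tosylhydrazone of 21 at C-7 (C-10′ of the target)
Conditions: TsNHNH2, EtOH, 50 °C
Reagents that add atoms: 4-methylbenzenesulfonohydrazide (tosylhydrazide), Cc1ccc(cc1)S(=O)(=O)NN
Why: Condensation of the ketone with tosylhydrazide gives the hydrazone needed for the reductive transposition without change at the stereocentre or the alkenes.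

Step 14
Reactants: 22 the tosylhydrazone
Product: 25 triethyl{[(6S,7E,10E,14E)-16-(2,5-dimethoxy-3-methylphenyl)-2,6,10,14-tetramethylhexadeca-2,7,10,14-tetraen-6-yl]oxy}silane, via boryl hydrazine 23 (not isolated), via allylic diazene 24 (not isolated)
Conditions: catecholborane, CHCl3, 0 °C; then NaOAc·3H2O, 60 °C
Reagents that add atoms: none
Why: Kabalka reduction, in which catecholborane reduces the C=N bond 1,2 and loss of sulfinate gives an allylic diazene whose retro-ene loss of N2 puts hydrogen on C-8′ and moves the double bond to C-9′/C-10′; the E geometry is expected because the bulky quaternary carbinol group avoids allylic strain in the six-membered transition state.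

Step 15
Reactants: 25 the silyl ether
Product: 26 (6S,7E,10E,14E)-16-(2,5-dimethoxy-3-methylphenyl)-2,6,10,14-tetramethylhexadeca-2,7,10,14-tetraen-6-ol
Conditions: Bu4NF, THF, 25 °C
Reagents that add atoms: none
Why: Fluoride-mediated desilylation frees the tertiary alcohol under non-acidic conditions that cannot ionise the allylic carbinol.

Step 16
Reactants: 26 the dimethyl ether alcohol
Product: 27 2-[(2E,6E,9E,11S)-11-hydroxy-3,7,11,15-tetramethylhexadeca-2,6,9,14-tetraen-1-yl]-6-methylcyclohexa-2,5-diene-1,4-dione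
Conditions: (NH4)2Ce(NO3)6 (2.5 equiv), MeCN/H2O (2:1), 0 °C, 15 min
Reagents that add atoms: water, O
Why: Oxidative demethylation of the 1,4-dimethoxyarene by (NH4)2Ce(NO3)6 gives the para-quinone under cold, brief conditions that the polyene and the tertiary allylic alcohol tolerate.

Step 17
Reactants: 27 the quinone
Product: 28 2-[(2E,6E,9E,11S)-11-hydroxy-3,7,11,15-tetramethylhexadeca-2,6,9,14-tetraen-1-yl]-6-methylbenzene-1,4-diol (target)
Conditions: Na2S2O4, THF/H2O, 25 °C, under argon
Reagents that add atoms: none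
Why: Dithionite reduction converts the quinone into the hydroquinone without affecting the alkenes or the stereocentre.

## Compound list
1 | 4-methoxy-2-methylphenol | COc1ccc(O)c(C)c1 | starting material
2 | 2-bromo-4-methoxy-6-methylphenol | COc1cc(C)c(O)c(Br)c1 | intermediate
3 | 1-bromo-2,5-dimethoxy-3-methylbenzene | COc1cc(C)c(OC)c(Br)c1 | intermediate
4 | geranyl bromide, (2E)-1-bromo-3,7-dimethylocta-2,6-diene | BrC/C=C(\C)CCC=C(C)C | starting material
5 | (2,5-dimethoxy-3-methylphenyl)lithium | [Li]c1cc(OC)cc(C)c1OC | intermediate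
6 | (2,5-dimethoxy-3-methylphenyl)copper | [Cu]c1cc(OC)cc(C)c1OC | intermediate
7 | 1-[(2E)-3,7-dimethylocta-2,6-dien-1-yl]-2,5-dimethoxy-3-methylbenzene | COc1cc(C)c(OC)c(C/C=C(\C)CCC=C(C)C)c1 | intermediate
8 | (2E,6E)-8-(2,5-dimethoxy-3-methylphenyl)-2,6-dimethylocta-2,6-dien-1-ol | COc1cc(C)c(OC)c(C/C=C(\C)CC/C=C(\C)CO)c1 | intermediate
9 | (2E,6E)-8-(2,5-dimethoxy-3-methylphenyl)-2,6-dimethylocta-2,6-dienal | COc1cc(C)c(OC)c(C/C=C(\C)CC/C=C(\C)C=O)c1 | intermediate
10 | geraniol, (2E)-3,7-dimethylocta-2,6-dien-1-ol | OC/C=C(\C)CCC=C(C)C | starting material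
11 | (2S,3S)-2,3-epoxygeraniol, [(2S,3S)-3-methyl-3-(4-methylpent-3-en-1-yl)oxiran-2-yl]methanol | OC[C@@H]1O[C@@]1(C)CCC=C(C)C | intermediate
12 | (2R,3S)-1-chloro-2,3-epoxy-3,7-dimethyloct-6-ene | ClC[C@@H]1O[C@@]1(C)CCC=C(C)C | intermediate
13 | lithium (3S)-1-chloro-3,7-dimethylocta-1,6-dien-3-olate (alkene geometry not defined) | [Li+].ClC=C[C@@](C)([O-])CCC=C(C)C | intermediate
14 | (3S)-3,7-dimethyloct-6-en-1-yn-3-ol, (S)-dehydrolinalool | C#C[C@@](C)(O)CCC=C(C)C | intermediate
15 | (4S)-4-methyl-5-methylidene-4-(4-methylpent-3-en-1-yl)-1,3-dioxolan-2-one | C=C1OC(=O)O[C@@]1(C)CCC=C(C)C | intermediate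
16 | (3S)-3-hydroxy-3,7-dimethyloct-6-en-2-one | CC(=O)[C@@](C)(O)CCC=C(C)C | intermediate
17 | (3S)-3,7-dimethyl-3-(triethylsilyloxy)oct-6-en-2-one | CC(=O)[C@@](C)(O[Si](CC)(CC)CC)CCC=C(C)C | intermediate
18 | lithium (3S)-3,7-dimethyl-3-(triethylsilyloxy)octa-1,6-dien-2-olate | [Li+].[O-]C(=C)[C@@](C)(O[Si](CC)(CC)CC)CCC=C(C)C | intermediate
19 | (6S,10E,14E)-16-(2,5-dimethoxy-3-methylphenyl)-9-hydroxy-2,6,10,14-tetramethyl-6-(triethylsilyloxy)hexadeca-2,10,14-trien-7-one, C-9 epimers | COc1cc(C)c(OC)c(C/C=C(\C)CC/C=C(\C)C(O)CC(=O)[C@@](C)(O[Si](CC)(CC)CC)CCC=C(C)C)c1 | intermediate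
20 | 9-acetate of 19 | COc1cc(C)c(OC)c(C/C=C(\C)CC/C=C(\C)C(OC(C)=O)CC(=O)[C@@](C)(O[Si](CC)(CC)CC)CCC=C(C)C)c1 | intermediate
21 | (6S,8E,10E,14E)-16-(2,5-dimethoxy-3-methylphenyl)-2,6,10,14-tetramethyl-6-(triethylsilyloxy)hexadeca-2,8,10,14-tetraen-7-one | COc1cc(C)c(OC)c(C/C=C(\C)CC/C=C(\C)/C=C/C(=O)[C@@](C)(O[Si](CC)(CC)CC)CCC=C(C)C)c1 | intermediate
22 | N′-tosylhydrazone of 21 (C=N geometry not defined) | COc1cc(C)c(OC)c(C/C=C(\C)CC/C=C(\C)/C=C/C(=NNS(=O)(=O)c2ccc(C)cc2)[C@@](C)(O[Si](CC)(CC)CC)CCC=C(C)C)c1 | intermediate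
23 | N-(1,3,2-benzodioxaborol-2-yl)-N′-tosylhydrazine from 1,2-reduction of 22 (C-7 epimers) | COc1cc(C)c(OC)c(C/C=C(\C)CC/C=C(\C)/C=C/C(N(NS(=O)(=O)c2ccc(C)cc2)B2Oc3ccccc3O2)[C@@](C)(O[Si](CC)(CC)CC)CCC=C(C)C)c1 | intermediate
24 | allylic diazene at C-7 (C-7 epimers) | COc1cc(C)c(OC)c(C/C=C(\C)CC/C=C(\C)/C=C/C(N=N)[C@@](C)(O[Si](CC)(CC)CC)CCC=C(C)C)c1 | intermediate
25 | triethyl{[(6S,7E,10E,14E)-16-(2,5-dimethoxy-3-methylphenyl)-2,6,10,14-tetramethylhexadeca-2,7,10,14-tetraen-6-yl]oxy}silane | COc1cc(C)c(OC)c(C/C=C(\C)CC/C=C(\C)C/C=C/[C@@](C)(O[Si](CC)(CC)CC)CCC=C(C)C)c1 | intermediate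
26 | (6S,7E,10E,14E)-16-(2,5-dimethoxy-3-methylphenyl)-2,6,10,14-tetramethylhexadeca-2,7,10,14-tetraen-6-ol | COc1cc(C)c(OC)c(C/C=C(\C)CC/C=C(\C)C/C=C/[C@@](C)(O)CCC=C(C)C)c1 | intermediate
27 | 2-[(2E,6E,9E,11S)-11-hydroxy-3,7,11,15-tetramethylhexadeca-2,6,9,14-tetraen-1-yl]-6-methylcyclohexa-2,5-diene-1,4-dione | CC1=CC(=O)C=C(C/C=C(\C)CC/C=C(\C)C/C=C/[C@@](C)(O)CCC=C(C)C)C1=O | intermediate
28 | 2-[(2E,6E,9E,11S)-11-hydroxy-3,7,11,15-tetramethylhexadeca-2,6,9,14-tetraen-1-yl]-6-methylbenzene-1,4-diol | Cc1cc(O)cc(C/C=C(\C)CC/C=C(\C)C/C=C/[C@@](C)(O)CCC=C(C)C)c1O | target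

## Count and risks
Total step count: 17. Longest linear sequence: 12 steps (steps 1–5 then 11–17, or steps 6–17).

The three steps most likely to fail:

Step 14 (with step 13). The ketone is hindered, the enone hydrazone can close to a pyrazoline, and the E/Z ratio of the new alkene rests on conformational control. The fallback sets out from 8 and 14 and comes back at 26. Alcohol 8 is converted (MsCl, Et3N; then LiBr, THF) into 1-[(2E,6E)-8-bromo-3,7-dimethylocta-2,6-dien-1-yl]-2,5-dimethoxy-3-methylbenzene F8. Copper-mediated alkynylation of F8 with 14 (CuI, NaI, K2CO3, DMF) gives (6S,10E,14E)-16-(2,5-dimethoxy-3-methylphenyl)-2,6,10,14-tetramethylhexadeca-2,10,14-trien-7-yn-6-ol F9. Hydroxyl-directed trans-hydroalumination of F9 with NaAlH2(OCH2CH2OMe)2 in THF gives 26 with a secured E alkene.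

Step 4. The selenium dioxide may also attack the inner C-4′ methylene of 7 and the yield is usually moderate. The fallback oxidises before the arene is attached; it sets out from 10 (and uses arylcopper 6 made from 3) and comes back at 8. Geraniol 10 is acetylated (Ac2O, pyridine) to geranyl acetate F1, whose inner alkene is deactivated by the allylic acetate. SeO2/t-BuOOH then gives (2E,6E)-8-hydroxy-3,7-dimethylocta-2,6-dien-1-yl acetate F2. Silylation (t-BuMe2SiCl, imidazole) gives (2E,6E)-8-[(tert-butyldimethylsilyl)oxy]-3,7-dimethylocta-2,6-dien-1-yl acetate F3. Methanolysis (K2CO3, MeOH) gives (2E,6E)-8-[(tert-butyldimethylsilyl)oxy]-3,7-dimethylocta-2,6-dien-1-ol F4. MsCl/Et3N then LiBr gives [(2E,6E)-8-bromo-2,6-dimethylocta-2,6-dien-1-yl]oxy(tert-butyl)dimethylsilane F5. Coupling of F5 with arylcopper 6 gives tert-butyl{[(2E,6E)-8-(2,5-dimethoxy-3-methylphenyl)-2,6-dimethylocta-2,6-dien-1-yl]oxy}dimethylsilane F6, and Bu4NF converts F6 into 8.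

Step 9. The carboxylative hydration may stall at the carbonate, or the 1,6-enyne may react otherwise at silver. The fallback sets out from 14 and comes back at 16. Ruthenium-catalysed Markovnikov hydrosilylation of 14 ([Cp*Ru(MeCN)3]PF6, (EtO)3SiH, CH2Cl2, 0 °C) gives (3S)-3,7-dimethyl-2-(triethoxysilyl)octa-1,6-dien-3-ol F7. Tamao–Fleming oxidation of F7 (H2O2, KF, KHCO3, THF/MeOH) gives 16.

## Further compounds
F1 | step 4 | geranyl acetate, (2E)-3,7-dimethylocta-2,6-dien-1-yl acetate | CC(=O)OC/C=C(\C)CCC=C(C)C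
F2 | step 4 | (2E,6E)-8-hydroxy-3,7-dimethylocta-2,6-dien-1-yl acetate | CC(=O)OC/C=C(\C)CC/C=C(\C)CO
F3 | step 4 | (2E,6E)-8-[(tert-butyldimethylsilyl)oxy]-3,7-dimethylocta-2,6-dien-1-yl acetate | CC(=O)OC/C=C(\C)CC/C=C(\C)CO[Si](C)(C)C(C)(C)C
F4 | step 4 | (2E,6E)-8-[(tert-butyldimethylsilyl)oxy]-3,7-dimethylocta-2,6-dien-1-ol | OC/C=C(\C)CC/C=C(\C)CO[Si](C)(C)C(C)(C)C
F5 | step 4 | [(2E,6E)-8-bromo-2,6-dimethylocta-2,6-dien-1-yl]oxy(tert-butyl)dimethylsilane | BrC/C=C(\C)CC/C=C(\C)CO[Si](C)(C)C(C)(C)C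
F6 | step 4 | tert-butyl{[(2E,6E)-8-(2,5-dimethoxy-3-methylphenyl)-2,6-dimethylocta-2,6-dien-1-yl]oxy}dimethylsilane | COc1cc(C)c(OC)c(C/C=C(\C)CC/C=C(\C)CO[Si](C)(C)C(C)(C)C)c1
F7 | step 9 | (3S)-3,7-dimethyl-2-(triethoxysilyl)octa-1,6-dien-3-ol | C=C([Si](OCC)(OCC)OCC)[C@@](C)(O)CCC=C(C)C
F8 | step 14 | 1-[(2E,6E)-8-bromo-3,7-dimethylocta-2,6-dien-1-yl]-2,5-dimethoxy-3-methylbenzene | COc1cc(C)c(OC)c(C/C=C(\C)CC/C=C(\C)CBr)c1
F9 | step 14 | (6S,10E,14E)-16-(2,5-dimethoxy-3-methylphenyl)-2,6,10,14-tetramethylhexadeca-2,10,14-trien-7-yn-6-ol | COc1cc(C)c(OC)c(C/C=C(\C)CC/C=C(\C)CC#C[C@@](C)(O)CCC=C(C)C)c1
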